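**Retrosynthetic overview**
1. The target is an all-trans 1-aryl-tetralin-2,3-dimethanol (ring A aromatic, ring B saturated). The last moves are protecting-group removal and reduction of a C3 ester; the C2 arm is carried as CH2OSi.
2. Ring B is cut at C4a–C4 and C2–C3: a two-carbon acrylate unit (C4=C3–CO2Me) is inserted between the iodinated ring A carbon C4a and the enol ether carbon C2 of an open-chain (R)-3,3-diarylpropanal silyl enol ether.
3. Enabling feature: on ring A, C8a (bearing C1) and C4a are ortho neighbours, and C2 and C3 each carry one oxygenated carbon. C3 plus its arm is therefore an acrylate (acceptor for the C4a aryl radical), and C2 plus its arm is an enol ether (acceptor for the electrophilic C3 radical), so ring B can close 6-exo.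
4. C1 is set by rhodium-catalysed asymmetric arylation of the ring A cinnamaldehyde; C2 is relayed from C1 in the key step; C3 is set by equilibration of the ester.
5. Ring order: ring A is bought and iodinated at C4a, then C1 is set, then ring B is formed in the key step; no other ring is made.

Key step: step 6

Remark: tetralin numbering is used throughout (C1 bears the pendant aryl, C2 and C3 the one-carbon arms, C4 is the benzylic CH2, ring A carries OMe at C5 and C6 and O at C7). The enantiomer of the diene ligand in step 4 is the one that delivers (R)-10; this is assigned by analogy and should be confirmed on the first run.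

**Step 1**
Reactants: 1 3-hydroxy-4,5-dimethoxybenzaldehyde
Product: 2 4,5-dimethoxy-3-[(triisopropylsilyl)oxy]benzaldehyde
Conditions: TIPSCl, imidazole, DMF, rt
Reagents that add atoms: triisopropylsilyl chloride, CC(C)[Si](Cl)(C(C)C)C(C)C
Why: Imidazole-promoted silylation of the phenol; the bulky, non-coordinating TIPS ether is chosen to shield its ortho position in step 2 and to last until step 9.

**Step 2**
Reactants: 2 4,5-dimethoxy-3-[(triisopropylsilyl)oxy]benzaldehyde
Product: 6 2-iodo-3,4-dimethoxy-5-[(triisopropylsilyl)oxy]benzaldehyde, via lithium amino alkoxide 3 (not isolated), via ortho-lithiated amino alkoxide 4 (not isolated), via iodinated amino alkoxide 5 (not isolated)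
Conditions: LiN(Me)CH2CH2NMe2 (from the diamine and n-BuLi), THF, −20 °C; n-BuLi (3 equiv), −20 °C; I2, −78 °C to rt; aq. NH4Cl/Na2S2O3
Reagents that add atoms: iodine, II
Why: Directed ortho-metalation with in situ protection of the aldehyde as its α-amino alkoxide; of the two ortho positions, the one flanked by the coordinating OMe should be lithiated and the one next to the bulky OTIPS group is blocked, and iodine quench with hydrolytic work-up returns the aldehyde.

**Step 3**
Reactants: 6 2-iodo-3,4-dimethoxy-5-[(triisopropylsilyl)oxy]benzaldehyde; 7 (triphenylphosphoranylidene)acetaldehyde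
Product: 8 (2E)-3-{2-iodo-3,4-dimethoxy-5-[(triisopropylsilyl)oxy]phenyl}prop-2-enal
Conditions: toluene, 90 °C
Reagents that add atoms: none
Why: Wittig olefination with a stabilised ylide should give the E enal.

**Step 4**
Reactants: 8 (2E)-3-{2-iodo-3,4-dimethoxy-5-[(triisopropylsilyl)oxy]phenyl}prop-2-enal; 9 [4-(benzyloxy)-3-methoxyphenyl]boronic acid
Product: 10 (3R)-3-[4-(benzyloxy)-3-methoxyphenyl]-3-{2-iodo-3,4-dimethoxy-5-[(triisopropylsilyl)oxy]phenyl}propanal
Conditions: [RhCl(C2H4)2]2 (2.5 mol%), chiral diene Ph-bod* (2,5-diphenylbicyclo[2.2.2]octa-2,5-diene, 5.5 mol%, enantiomer selected for R), KOH (0.3 equiv), dioxane/H2O 10:1, 40 °C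
Reagents that add atoms: none
Why: Hayashi–Miyaura reaction, the rhodium/chiral diene-catalysed asymmetric 1,4-addition of an arylboronic acid to a cinnamaldehyde; the ligand decides the face of aryl transfer and so sets C1 as R, and diene ligands favour 1,4- over 1,2-addition.

**Step 5**
Reactants: 10 (3R)-3-[4-(benzyloxy)-3-methoxyphenyl]-3-{2-iodo-3,4-dimethoxy-5-[(triisopropylsilyl)oxy]phenyl}propanal
Product: 11 triisopropyl{[(1Z,3R)-3-[4-(benzyloxy)-3-methoxyphenyl]-3-{2-iodo-3,4-dimethoxy-5-[(triisopropylsilyl)oxy]phenyl}prop-1-en-1-yl]oxy}silane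
Conditions: TIPSOTf, Et3N, CH2Cl2, 0 °C to rt
Reagents that add atoms: triisopropylsilyl trifluoromethanesulfonate, CC(C)[Si](OS(=O)(=O)C(F)(F)F)(C(C)C)C(C)C
Why: Soft enolisation and O-silylation of the aldehyde should give the silyl enol ether, mainly as the Z isomer (any E isomer is carried along and leads to the same product); C1 is not α to the carbonyl and is untouched.

**Step 6**
Reactants: 11 triisopropyl{[(1Z,3R)-3-[4-(benzyloxy)-3-methoxyphenyl]-3-{2-iodo-3,4-dimethoxy-5-[(triisopropylsilyl)oxy]phenyl}prop-1-en-1-yl]oxy}silane; 12 methyl acrylate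
Product: 16 methyl (1R,2S)-1-[4-(benzyloxy)-3-methoxyphenyl]-5,6-dimethoxy-7-[(triisopropylsilyl)oxy]-2-{[(triisopropylsilyl)oxy]methyl}-1,2,3,4-tetrahydronaphthalene-3-carboxylate as a mixture of C3 epimers, via aryl radical 13 (not isolated), via ester radical 14 (not isolated), via siloxyalkyl radical 15 (not isolated)
Conditions: Bu3SnH (2 equiv, syringe pump, 8 h), AIBN (0.2 equiv), methyl acrylate (8 equiv, 0.3 M), t-BuOH, 80 °C
Reagents that add atoms: none
Why: Proposed new method: Bu3Sn• abstracts iodine from C4a to give σ-aryl radical 13, which adds to the CH2 terminus of methyl acrylate (C4a–C4 bond) to give the electrophilic α-ester radical 14; this attacks the electron-rich enol ether carbon C2 (C3–C2 bond) to give the α-silyloxyalkyl radical 15, which is reduced by Bu3SnH. The closest known chemistry is the tin hydride Giese addition of aryl iodides to acrylates, radical addition–cyclisation annulations, and the cyclisation of α-carbonyl radicals onto silyl enol ethers; new is their combination into an intermolecular [4+2] annulation on a benzhydryl enol ether. Ring B closes in the 6-exo-trig mode, favoured over 7-endo by ring size and by polarity, since attack at C2 leaves the radical on the oxygen-bearing carbon. C2 is set by C1: allylic 1,3-strain with the Z silyloxy group holds the C1–H bond in the plane of the enol ether, so ring A and the pendant aryl lie on opposite faces, and the radical, tied to ring A, can only reach the face on its own side, which places the C2 arm trans to the pendant aryl; C3 is formed without reliable control but is α to the ester and is corrected in step 7. Site selectivity on ring A comes from the position of the iodine (C4a, not C8), and the order of events from rates: a low stationary Bu3SnH concentration and excess acrylate favour addition over reduction of 13, and the phenylene-constrained, polarity-matched closure of 14 should outrun telomerisation and 1,5-hydrogen transfer from C1–H.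

**Step 7**
Reactants: 16 methyl (1R,2S)-1-[4-(benzyloxy)-3-methoxyphenyl]-5,6-dimethoxy-7-[(triisopropylsilyl)oxy]-2-{[(triisopropylsilyl)oxy]methyl}-1,2,3,4-tetrahydronaphthalene-3-carboxylate (C3 epimers)
Product: 17 methyl (1R,2S,3S)-1-[4-(benzyloxy)-3-methoxyphenyl]-5,6-dimethoxy-7-[(triisopropylsilyl)oxy]-2-{[(triisopropylsilyl)oxy]methyl}-1,2,3,4-tetrahydronaphthalene-3-carboxylate
Conditions: KOt-Bu (0.3 equiv), t-BuOH/THF 1:4, rt; AcOH quench
Reagents that add atoms: none
Why: Enolate-mediated epimerisation at the ester α-carbon C3 should converge on the thermodynamic isomer with the C1, C2 and C3 substituents all equatorial (2,3-trans); C1 and C2 carry no acidic hydrogen and the hindered alkoxide should leave the TIPS ethers intact.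

**Step 8**
Reactants: 17 methyl (1R,2S,3S)-1-[4-(benzyloxy)-3-methoxyphenyl]-5,6-dimethoxy-7-[(triisopropylsilyl)oxy]-2-{[(triisopropylsilyl)oxy]methyl}-1,2,3,4-tetrahydronaphthalene-3-carboxylate
Product: 18 [(1R,2S,3S)-1-[4-(benzyloxy)-3-methoxyphenyl]-5,6-dimethoxy-7-[(triisopropylsilyl)oxy]-2-{[(triisopropylsilyl)oxy]methyl}-1,2,3,4-tetrahydronaphthalen-3-yl]methanol
Conditions: LiAlH4, THF, 0 °C
Reagents that add atoms: none
Why: Hydride reduction of the methyl ester to the primary alcohol; no stereocentre is touched and TIPS ethers should tolerate LiAlH4 at 0 °C.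

**Step 9**
Reactants: 18 [(1R,2S,3S)-1-[4-(benzyloxy)-3-methoxyphenyl]-5,6-dimethoxy-7-[(triisopropylsilyl)oxy]-2-{[(triisopropylsilyl)oxy]methyl}-1,2,3,4-tetrahydronaphthalen-3-yl]methanol
Product: 19 (1R,2S,3S)-1-[4-(benzyloxy)-3-methoxyphenyl]-2,3-bis(hydroxymethyl)-5,6-dimethoxy-1,2,3,4-tetrahydronaphthalen-7-ol
Conditions: n-Bu4NF (3 equiv), THF, rt; H2O
Reagents that add atoms: none
Why: Fluoride-mediated cleavage of the aryl and the primary alkyl silyl ether.

**Step 10**
Reactants: 19 (1R,2S,3S)-1-[4-(benzyloxy)-3-methoxyphenyl]-2,3-bis(hydroxymethyl)-5,6-dimethoxy-1,2,3,4-tetrahydronaphthalen-7-ol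
Product: 20 (1R,2S,3S)-1-(4-hydroxy-3-methoxyphenyl)-2,3-bis(hydroxymethyl)-5,6-dimethoxy-1,2,3,4-tetrahydronaphthalen-7-ol (target)
Conditions: H2 (1 atm), 10% Pd/C, MeOH/EtOAc, rt
Reagents that add atoms: none
Why: Catalytic hydrogenolysis of the benzyl aryl ether; nothing else in the molecule is reducible under these conditions.

**Compound list**
1 | 3-hydroxy-4,5-dimethoxybenzaldehyde | COc1cc(C=O)cc(O)c1OC | starting material
2 | 4,5-dimethoxy-3-[(triisopropylsilyl)oxy]benzaldehyde | COc1cc(C=O)cc(O[Si](C(C)C)(C(C)C)C(C)C)c1OC | intermediate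
3 | lithium amino alkoxide (adduct of 2 with lithium N,N,N'-trimethylethylenediamide) | COc1cc(C(O[Li])N(C)CCN(C)C)cc(O[Si](C(C)C)(C(C)C)C(C)C)c1OC | intermediate
4 | ortho-lithiated amino alkoxide (C–Li between the CH(OLi)N carbon and the OMe-bearing carbon) | COc1c([Li])c(C(O[Li])N(C)CCN(C)C)cc(O[Si](C(C)C)(C(C)C)C(C)C)c1OC | intermediate
5 | iodinated amino alkoxide | COc1c(I)c(C(O[Li])N(C)CCN(C)C)cc(O[Si](C(C)C)(C(C)C)C(C)C)c1OC | intermediate
6 | 2-iodo-3,4-dimethoxy-5-[(triisopropylsilyl)oxy]benzaldehyde | COc1c(I)c(C=O)cc(O[Si](C(C)C)(C(C)C)C(C)C)c1OC | intermediate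
7 | (triphenylphosphoranylidene)acetaldehyde | O=CC=P(c1ccccc1)(c1ccccc1)c1ccccc1 | starting material
8 | (2E)-3-{2-iodo-3,4-dimethoxy-5-[(triisopropylsilyl)oxy]phenyl}prop-2-enal | COc1c(I)c(/C=C/C=O)cc(O[Si](C(C)C)(C(C)C)C(C)C)c1OC | intermediate
9 | [4-(benzyloxy)-3-methoxyphenyl]boronic acid | COc1cc(B(O)O)ccc1OCc1ccccc1 | starting material
10 | (3R)-3-[4-(benzyloxy)-3-methoxyphenyl]-3-{2-iodo-3,4-dimethoxy-5-[(triisopropylsilyl)oxy]phenyl}propanal | COc1cc([C@@H](CC=O)c2cc(O[Si](C(C)C)(C(C)C)C(C)C)c(OC)c(OC)c2I)ccc1OCc1ccccc1 | intermediate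
11 | (1Z,3R)-silyl enol ether of 10 | COc1cc([C@@H](/C=C\O[Si](C(C)C)(C(C)C)C(C)C)c2cc(O[Si](C(C)C)(C(C)C)C(C)C)c(OC)c(OC)c2I)ccc1OCc1ccccc1 | intermediate
12 | methyl acrylate | C=CC(=O)OC | starting material
13 | aryl radical (radical at C4a) | COc1cc([C@@H](/C=C\O[Si](C(C)C)(C(C)C)C(C)C)c2cc(O[Si](C(C)C)(C(C)C)C(C)C)c(OC)c(OC)[c]2)ccc1OCc1ccccc1 | intermediate
14 | ester radical (radical at C3 after addition to acrylate) | COc1cc([C@@H](/C=C\O[Si](C(C)C)(C(C)C)C(C)C)c2cc(O[Si](C(C)C)(C(C)C)C(C)C)c(OC)c(OC)c2C[CH]C(=O)OC)ccc1OCc1ccccc1 | intermediate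
15 | siloxyalkyl radical (ring B closed, radical on the C2 arm) | COc1cc([C@@H]2c3cc(O[Si](C(C)C)(C(C)C)C(C)C)c(OC)c(OC)c3CC(C(=O)OC)[C@H]2[CH]O[Si](C(C)C)(C(C)C)C(C)C)ccc1OCc1ccccc1 | intermediate
16 | methyl (1R,2S)-1-[4-(benzyloxy)-3-methoxyphenyl]-5,6-dimethoxy-7-[(triisopropylsilyl)oxy]-2-{[(triisopropylsilyl)oxy]methyl}-1,2,3,4-tetrahydronaphthalene-3-carboxylate, C3 epimers | COc1cc([C@@H]2c3cc(O[Si](C(C)C)(C(C)C)C(C)C)c(OC)c(OC)c3CC(C(=O)OC)[C@H]2CO[Si](C(C)C)(C(C)C)C(C)C)ccc1OCc1ccccc1 | intermediate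
17 | methyl (1R,2S,3S)-1-[4-(benzyloxy)-3-methoxyphenyl]-5,6-dimethoxy-7-[(triisopropylsilyl)oxy]-2-{[(triisopropylsilyl)oxy]methyl}-1,2,3,4-tetrahydronaphthalene-3-carboxylate | COc1cc([C@@H]2c3cc(O[Si](C(C)C)(C(C)C)C(C)C)c(OC)c(OC)c3C[C@H](C(=O)OC)[C@H]2CO[Si](C(C)C)(C(C)C)C(C)C)ccc1OCc1ccccc1 | intermediate
18 | [(1R,2S,3S)-1-[4-(benzyloxy)-3-methoxyphenyl]-5,6-dimethoxy-7-[(triisopropylsilyl)oxy]-2-{[(triisopropylsilyl)oxy]methyl}-1,2,3,4-tetrahydronaphthalen-3-yl]methanol | COc1cc([C@@H]2c3cc(O[Si](C(C)C)(C(C)C)C(C)C)c(OC)c(OC)c3C[C@H](CO)[C@H]2CO[Si](C(C)C)(C(C)C)C(C)C)ccc1OCc1ccccc1 | intermediate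
19 | (1R,2S,3S)-1-[4-(benzyloxy)-3-methoxyphenyl]-2,3-bis(hydroxymethyl)-5,6-dimethoxy-1,2,3,4-tetrahydronaphthalen-7-ol | COc1cc([C@@H]2c3cc(O)c(OC)c(OC)c3C[C@H](CO)[C@H]2CO)ccc1OCc1ccccc1 | intermediate
20 | (1R,2S,3S)-1-(4-hydroxy-3-methoxyphenyl)-2,3-bis(hydroxymethyl)-5,6-dimethoxy-1,2,3,4-tetrahydronaphthalen-7-ol | COc1cc([C@@H]2c3cc(O)c(OC)c(OC)c3C[C@H](CO)[C@H]2CO)ccc1O | target

**Step count and risks**
Total steps: 10. Longest linear sequence: 10 steps (from 1).

Steps most likely to fail: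

1. Step 6. The aryl radical may be reduced before it meets the acrylate, the α-ester radical may telomerise or abstract the C1 hydrogen instead of cyclising, and facial control at C2 may be incomplete. Fallback (known reactions, from 10, back at 19): the two bonds are made one after the other. Aldehyde 10 is oxidised (NaClO2, NaH2PO4, 2-methyl-2-butene; Pinnick oxidation) to the carboxylic acid F1 and esterified (TMSCHN2, MeOH/toluene) to the methyl ester F2. Negishi coupling of the aryl iodide with BrZnCH2CH2CO2Me (Pd2(dba)3, SPhos, THF, 50 °C) forms the C4a–C4 bond and gives the diester F3. Double deprotonation (LDA, THF, −78 °C) and oxidation of the bis-enolate with CuBr2 closes ring B by intramolecular oxidative enolate coupling (C2–C3 bond). Equilibration with KOt-Bu then gives the all-trans tetralin diester F4, in which C2 and C3 are both epimerisable and so thermodynamically set. LiAlH4 gives the diol F5, and n-Bu4NF returns 19.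

2. Step 2. Lithiation may occur partly at the position next to the silyl ether, or the butyllithium may attack the silyl group, giving regioisomeric or desilylated material. Fallback (from 2, back at 6): catalytic C–H activation replaces stoichiometric lithiation. Pd(OAc)2 (10 mol%) with an anthranilic acid-type transient imine directing group and N-iodosuccinimide in AcOH/HFIP at 60 °C should palladate and iodinate the less hindered ortho C–H, the one beside OMe and not beside OTIPS, giving 6 directly; no new compound is formed.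

3. Step 4. Conversion or enantioselectivity may be low because of the ortho-iodo substituent, and 1,2-addition to the aldehyde may compete. Fallback (from 6, back at 10): auxiliary control replaces catalyst control. Horner–Wadsworth–Emmons reaction of 6 with diethyl {2-oxo-2-[(4S)-2-oxo-4-phenyl-1,3-oxazolidin-3-yl]ethyl}phosphonate (LiCl, i-Pr2NEt, MeCN) gives the N-enoyl oxazolidinone F6. Copper-mediated addition of [4-(benzyloxy)-3-methoxyphenyl]magnesium bromide (CuBr·SMe2, THF, −40 °C), anti to the 4-phenyl group of the chelated imide, gives the conjugate adduct F7 with C1 as R. LiBH4 (THF/MeOH) gives the alcohol F8, and Dess–Martin periodinane returns 10.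

**Further compounds**
F1 | step 6 | (3R)-3-[4-(benzyloxy)-3-methoxyphenyl]-3-{2-iodo-3,4-dimethoxy-5-[(triisopropylsilyl)oxy]phenyl}propanoic acid | COc1cc([C@@H](CC(=O)O)c2cc(O[Si](C(C)C)(C(C)C)C(C)C)c(OC)c(OC)c2I)ccc1OCc1ccccc1
F2 | step 6 | methyl (3R)-3-[4-(benzyloxy)-3-methoxyphenyl]-3-{2-iodo-3,4-dimethoxy-5-[(triisopropylsilyl)oxy]phenyl}propanoate | COc1cc([C@@H](CC(=O)OC)c2cc(O[Si](C(C)C)(C(C)C)C(C)C)c(OC)c(OC)c2I)ccc1OCc1ccccc1
F3 | step 6 | methyl (3R)-3-[4-(benzyloxy)-3-methoxyphenyl]-3-{3,4-dimethoxy-2-(3-methoxy-3-oxopropyl)-5-[(triisopropylsilyl)oxy]phenyl}propanoate | COc1cc([C@@H](CC(=O)OC)c2cc(O[Si](C(C)C)(C(C)C)C(C)C)c(OC)c(OC)c2CCC(=O)OC)ccc1OCc1ccccc1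
F4 | step 6 | dimethyl (1R,2S,3S)-1-[4-(benzyloxy)-3-methoxyphenyl]-5,6-dimethoxy-7-[(triisopropylsilyl)oxy]-1,2,3,4-tetrahydronaphthalene-2,3-dicarboxylate | COc1cc([C@@H]2c3cc(O[Si](C(C)C)(C(C)C)C(C)C)c(OC)c(OC)c3C[C@H](C(=O)OC)[C@H]2C(=O)OC)ccc1OCc1ccccc1
F5 | step 6 | [(1R,2S,3S)-1-[4-(benzyloxy)-3-methoxyphenyl]-5,6-dimethoxy-7-[(triisopropylsilyl)oxy]-1,2,3,4-tetrahydronaphthalene-2,3-diyl]dimethanol | COc1cc([C@@H]2c3cc(O[Si](C(C)C)(C(C)C)C(C)C)c(OC)c(OC)c3C[C@H](CO)[C@H]2CO)ccc1OCc1ccccc1
F0 | step 2 | none | none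
F6 | step 4 | (4S)-3-[(2E)-3-{2-iodo-3,4-dimethoxy-5-[(triisopropylsilyl)oxy]phenyl}prop-2-enoyl]-4-phenyl-1,3-oxazolidin-2-one | O=C(/C=C/c1cc(O[Si](C(C)C)(C(C)C)C(C)C)c(OC)c(OC)c1I)N1[C@@H](c2ccccc2)COC1=O
F7 | step 4 | (4S)-3-[(3R)-3-[4-(benzyloxy)-3-methoxyphenyl]-3-{2-iodo-3,4-dimethoxy-5-[(triisopropylsilyl)oxy]phenyl}propanoyl]-4-phenyl-1,3-oxazolidin-2-one | COc1cc([C@@H](CC(=O)N2[C@@H](c3ccccc3)COC2=O)c2cc(O[Si](C(C)C)(C(C)C)C(C)C)c(OC)c(OC)c2I)ccc1OCc1ccccc1
F8 | step 4 | (3R)-3-[4-(benzyloxy)-3-methoxyphenyl]-3-{2-iodo-3,4-dimethoxy-5-[(triisopropylsilyl)oxy]phenyl}propan-1-ol | COc1cc([C@@H](CCO)c2cc(O[Si](C(C)C)(C(C)C)C(C)C)c(OC)c(OC)c2I)ccc1OCc1ccccc1
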